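## Retrosynthetic overview

- The target is (13R)-20-acetoxy-2α-angeloyloxylabda-7,14-diene-3α,13-diol, a normal-series labdane. No ring is formed: rings A and B, all 20 skeletal carbons and C5, C9, C10 and C13 come from (−)-sclareol. Only C–O bonds are made.
- The 3α-OH and free 13-OH come from a 2α-angeloyloxy-3-ketone by axial-alcohol-selective reduction and desilylation. That ketone comes from the 3-ketone and angelic acid by C2–O bond formation (nitrone acyl-transfer [3,3] shift).
- The 20-OAc and 7-ene come from a 7α-bromo-8β,20-ether by zinc reductive opening. The ether comes from the 7α-bromo-8β-ol by C20–O bond formation (alkoxyl-radical 1,5-HAT), and the bromohydrin comes from the 7-ene.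
- The 7-ene comes from the 8(17)-ene, which comes from the 8α-ol of sclareol. The 3-ketone comes from enzymatic C3–H hydroxylation of sclareol followed by oxidation.

Assumption: natural (−)-sclareol counts as the cheap commercial starting material, and the P450 variant is expressed in house and counts as a catalyst.

## Route

Step 1
Reactants: 1 (−)-sclareol [(13R)-labd-14-ene-8α,13-diol]
Product: 2 3β-hydroxysclareol [(13R)-labd-14-ene-3β,8α,13-triol]
Conditions: engineered cytochrome P450 BM3 variant (C3-selective, E. coli lysate), NADP+ (cat.), Na2HPO3, phosphite dehydrogenase, air, KH2PO4/K2HPO4 buffer pH 8, 5% EtOH, 25 °C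
Reagents that add atoms: dioxygen O=O
Why: Enzymatic C–H hydroxylation by P450 oxygen rebound at C3 of sclareol is an established preparative reaction of this enzyme family, it replaces the equatorial 3β-H with retention, and it leaves the vinyl carbinol untouched.

Step 2
Reactants: 2 3β-hydroxysclareol
Product: 3 3-oxosclareol [(13R)-8α,13-dihydroxylabd-14-en-3-one]
Conditions: n-Pr4N[RuO4] (5 mol%), NMO, 4 Å MS, CH2Cl2, 23 °C
Reagents that add atoms: none
Why: The Ley–Griffith oxidation can only touch the single secondary alcohol because the other two hydroxyls are tertiary, and the C3 stereocentre is erased on purpose so that step 9 can reset it as 3α.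

Step 3
Reactants: 3 3-oxosclareol
Product: 6 (13R)-13-(triethylsilyloxy)labda-8(17),14-dien-3-one, via 13-O-TES ether 4 (not isolated), via 8α-chlorosulfite 5 (not isolated)
Conditions: TESOTf (1.05 equiv), 2,6-lutidine, CH2Cl2, −78 °C; then pyridine, SOCl2, −78 → 0 °C
Reagents that add atoms: triethylsilyl trifluoromethanesulfonate CC[Si](CC)(CC)OS(=O)(=O)C(F)(F)F; thionyl chloride O=S(Cl)Cl (its atoms are carried only by 5)
Why: The acyclic, linalool-like 13-OH is silylated much faster than the ring 8α-OH wedged next to C9 and C10, and the following chlorosulfite E2-type dehydration loses a C17 hydrogen because the equatorial leaving group has no antiperiplanar ring hydrogen, so no free C8 cation forms for the 13-oxygen to trap and no stereocentre is created.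

Step 4
Reactants: 6 (13R)-13-(triethylsilyloxy)labda-8(17),14-dien-3-one
Product: 7 (13R)-13-(triethylsilyloxy)labda-7,14-dien-3-one
Conditions: chloro[(R,R)-N,N'-bis(3,5-di-tert-butylsalicylidene)cyclohexane-1,2-diaminato]cobalt (C36H52ClCoN2O2, 3 mol%), PhSiH3 (10 mol%), degassed benzene, 23 °C
Reagents that add atoms: none
Why: In this cobalt-hydride MHAT alkene isomerisation, reversible H-atom transfer to C17 gives the tertiary C8 radical and the bulky cobalt complex takes back the exposed C7–H rather than the buried C9–H, so 6 (and any 7 already in it) converges on the trisubstituted 7-ene, while the vinyl group has no allylic hydrogen and is returned unchanged.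

Step 5
Reactants: 7 (13R)-13-(triethylsilyloxy)labda-7,14-dien-3-one
Product: 8 (13R)-7α-bromo-8β-hydroxy-13-(triethylsilyloxy)labd-14-en-3-one
Conditions: NBS (1.05 equiv), acetone/H2O 5:1, 0 °C, dark
Reagents that add atoms: N-bromosuccinimide O=C1CCC(=O)N1Br; water O
Why: In this bromohydrin formation the more electron-rich trisubstituted alkene takes Br+ on the α face (the β face is shielded by the axial C20 methyl) and water opens the bromonium ion at tertiary C8 in the Markovnikov and trans-diaxial (Fürst–Plattner) sense, which sets 7α-Br and 8β-OH, while the masked 13-oxygen cannot bromoetherify.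

Step 6
Reactants: 8 (13R)-7α-bromo-8β-hydroxy-13-(triethylsilyloxy)labd-14-en-3-one
Product: 11 (13R)-7α-bromo-8β,20-epoxy-13-(triethylsilyloxy)labd-14-en-3-one, via 8β-hypoiodite 9 (not isolated), via 20-iodo-8β-alcohol 10 (not isolated)
Conditions: PhI(OAc)2 (1.5 equiv), I2 (0.6 equiv), cyclohexane/CH2Cl2 4:1, tungsten lamp, 25 °C
Reagents that add atoms: iodine [I][I] (iodine is carried only by 9 and 10, none stays in 11)
Why: This Suárez hypoiodite reaction follows the logic of the classical bromohydrin to 6β,19-ether route to 19-hydroxy steroids: O–I homolysis gives the axial 8β-alkoxyl radical, whose only 1,3-diaxial C–H partner is C20, so 1,5-HAT, iodine transfer and 5-exo closure form the C20–O bond without touching a stereocentre.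

Step 7
Reactants: 11 (13R)-7α-bromo-8β,20-epoxy-13-(triethylsilyloxy)labd-14-en-3-one
Product: 13 (13R)-20-acetoxy-13-(triethylsilyloxy)labda-7,14-dien-3-one, via 20-alcohol 12 (not isolated)
Conditions: Zn dust, AcOH (5 equiv), i-PrOH/THF, 40 °C; filter, concentrate; then Ac2O, pyridine, DMAP (cat.), CH2Cl2, 23 °C
Reagents that add atoms: acetic anhydride CC(=O)OC(C)=O
Why: In this Boord-type zinc reductive elimination the antiperiplanar axial 7α-Br and 8β-O bonds collapse to regenerate the 7-ene regiospecifically and leave the oxygen on C20, and routine acetylation of the only free hydroxyl follows.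

Step 8
Reactants: 13 (13R)-20-acetoxy-13-(triethylsilyloxy)labda-7,14-dien-3-one; 14 angelic acid [(Z)-2-methylbut-2-enoic acid]
Product: 19 (13R)-20-acetoxy-2α-angeloyloxy-13-(triethylsilyloxy)labda-7,14-dien-3-one, via N-methyl nitrone 15 (not isolated), via mixed anhydride 16 (not isolated), via N-acyloxy enamine 17 (not isolated), via 2α-acyloxy imine 18 (not isolated)
Conditions: (a) MeNHOH·HCl (1.5 equiv), pyridine, 4 Å MS, ClCH2CH2Cl, 60 °C; (b) 16 (made apart from 14, 2,4,6-Cl3C6H2COCl, Et3N, toluene, 23 °C), Et3N, 0 → 40 °C; (c) 10% aq. citric acid, THF, 23 °C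
Reagents that add atoms: angelic acid C/C=C(/C)C(=O)O; N-methylhydroxylamine hydrochloride CNO.Cl (its oxygen ends as the ester C=O oxygen, N and CH3 are carried only by 15, 17 and 18); water O (new C3=O oxygen); 2,4,6-trichlorobenzoyl chloride O=C(Cl)c1c(Cl)cc(Cl)cc1Cl (carried only by 16)
Why: Proposed new method: one-flask α-oxyacylation of a neopentyl ketone with a free, geometry-labile enoic acid, in which (i) the small α-effect nucleophile MeNHOH condenses even with the 4,4-dimethyl ketone to give nitrone 15, (ii) the nitrone oxygen is acylated at the unhindered angeloyl carbonyl of Yamaguchi anhydride 16 with no nucleophilic catalyst present to isomerise Z to E, (iii) Et3N removes H-2, the only enolisable position because C4 is quaternary, to give 17, (iv) the weak N–O bond drives a concerted 1-aza-1'-oxa [3,3] shift that delivers the acyl oxygen to the α face of C2, the β face being closed by the two syn-axial groups C10–CH2OAc and 4β-CH3, which forms the C2–O bond as the equatorial and thermodynamically preferred 2α epimer, and (v) mild hydrolysis of 18 frees the ketone, all without an external oxidant so both alkenes survive; the closest known reaction types are the acylation–rearrangement of cyclic ketonitrones with acyl chlorides and the α-oxyacylation of ketones with N-alkyl-O-acylhydroxylamine salts, neither shown with a mixed anhydride of a free (Z)-enoic acid or on a 4,4-dimethyl-3-oxo terpenoid.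

Step 9
Reactants: 19 (13R)-20-acetoxy-2α-angeloyloxy-13-(triethylsilyloxy)labda-7,14-dien-3-one
Product: 21 (13R)-20-acetoxy-2α-angeloyloxylabda-7,14-diene-3α,13-diol (target), via 13-O-TES target ether 20 (not isolated)
Conditions: Li[HB(s-Bu)3] (L-Selectride, 1.2 equiv), THF, −78 °C; then HF·pyridine, pyridine, THF, −78 → 23 °C
Reagents that add atoms: none
Why: In this bulky trialkylborohydride reduction the reagent avoids the axial path past H-1α and H-5α and attacks along the equatorial trajectory from the β side, which sets the axial 3α-OH as known for 4,4-dimethyl-3-oxo terpenoids, the cold acidic quench suppresses acyl migration (the equatorial 2-O-acyl isomer is the more stable one in any case), and buffered HF·pyridine removes the silyl ether without ionising the tertiary allylic alcohol.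

## Compound list

1 | (−)-sclareol, (13R)-labd-14-ene-8α,13-diol | C=C[C@](C)(O)CC[C@H]1[C@](C)(O)CC[C@H]2C(C)(C)CCC[C@]12C | starting material
2 | 3β-hydroxysclareol | C=C[C@](C)(O)CC[C@H]1[C@](C)(O)CC[C@H]2C(C)(C)[C@@H](O)CC[C@]12C | intermediate
3 | 3-oxosclareol | C=C[C@](C)(O)CC[C@H]1[C@](C)(O)CC[C@H]2C(C)(C)C(=O)CC[C@]12C | intermediate
4 | (13R)-8α-hydroxy-13-(triethylsilyloxy)labd-14-en-3-one | C=C[C@](C)(O[Si](CC)(CC)CC)CC[C@H]1[C@](C)(O)CC[C@H]2C(C)(C)C(=O)CC[C@]12C | intermediate
5 | 8α-chlorosulfite of 4 | C=C[C@](C)(O[Si](CC)(CC)CC)CC[C@H]1[C@](C)(OS(=O)Cl)CC[C@H]2C(C)(C)C(=O)CC[C@]12C | intermediate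
6 | (13R)-13-(triethylsilyloxy)labda-8(17),14-dien-3-one | C=C[C@](C)(O[Si](CC)(CC)CC)CC[C@H]1C(=C)CC[C@H]2C(C)(C)C(=O)CC[C@]12C | intermediate
7 | (13R)-13-(triethylsilyloxy)labda-7,14-dien-3-one | C=C[C@](C)(O[Si](CC)(CC)CC)CC[C@H]1C(C)=CC[C@H]2C(C)(C)C(=O)CC[C@]12C | intermediate
8 | (13R)-7α-bromo-8β-hydroxy-13-(triethylsilyloxy)labd-14-en-3-one | C=C[C@](C)(O[Si](CC)(CC)CC)CC[C@H]1[C@@](C)(O)[C@H](Br)C[C@H]2C(C)(C)C(=O)CC[C@]12C | intermediate
9 | 8β-hypoiodite of 8 | C=C[C@](C)(O[Si](CC)(CC)CC)CC[C@H]1[C@@](C)(OI)[C@H](Br)C[C@H]2C(C)(C)C(=O)CC[C@]12C | intermediate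
10 | (13R)-7α-bromo-8β-hydroxy-20-iodo-13-(triethylsilyloxy)labd-14-en-3-one | C=C[C@](C)(O[Si](CC)(CC)CC)CC[C@H]1[C@@](C)(O)[C@H](Br)C[C@H]2C(C)(C)C(=O)CC[C@]12CI | intermediate
11 | (13R)-7α-bromo-8β,20-epoxy-13-(triethylsilyloxy)labd-14-en-3-one | C=C[C@](C)(O[Si](CC)(CC)CC)CC[C@H]1[C@@](C)(O3)[C@H](Br)C[C@H]2C(C)(C)C(=O)CC[C@]12C3 | intermediate
12 | (13R)-20-hydroxy-13-(triethylsilyloxy)labda-7,14-dien-3-one | C=C[C@](C)(O[Si](CC)(CC)CC)CC[C@H]1C(C)=CC[C@H]2C(C)(C)C(=O)CC[C@]12CO | intermediate
13 | (13R)-20-acetoxy-13-(triethylsilyloxy)labda-7,14-dien-3-one | C=C[C@](C)(O[Si](CC)(CC)CC)CC[C@H]1C(C)=CC[C@H]2C(C)(C)C(=O)CC[C@]12COC(C)=O | intermediate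
14 | angelic acid, (Z)-2-methylbut-2-enoic acid | C/C=C(/C)C(=O)O | starting material
15 | N-methyl nitrone of 13 (C=N geometry not defined) | C=C[C@](C)(O[Si](CC)(CC)CC)CC[C@H]1C(C)=CC[C@H]2C(C)(C)C(=[N+](C)[O-])CC[C@]12COC(C)=O | intermediate
16 | angelic 2,4,6-trichlorobenzoic anhydride | C/C=C(/C)C(=O)OC(=O)c1c(Cl)cc(Cl)cc1Cl | intermediate
17 | 3-[N-(angeloyloxy)-N-methylamino]-2-ene derived from 15 | C=C[C@](C)(O[Si](CC)(CC)CC)CC[C@H]1C(C)=CC[C@H]2C(C)(C)C(N(C)OC(=O)/C(C)=C\C)=CC[C@]12COC(C)=O | intermediate
18 | 2α-angeloyloxy-3-(N-methylimine) (C=N geometry not defined) | C=C[C@](C)(O[Si](CC)(CC)CC)CC[C@H]1C(C)=CC[C@H]2C(C)(C)C(=NC)[C@H](OC(=O)/C(C)=C\C)C[C@]12COC(C)=O | intermediate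
19 | (13R)-20-acetoxy-2α-angeloyloxy-13-(triethylsilyloxy)labda-7,14-dien-3-one | C=C[C@](C)(O[Si](CC)(CC)CC)CC[C@H]1C(C)=CC[C@H]2C(C)(C)C(=O)[C@H](OC(=O)/C(C)=C\C)C[C@]12COC(C)=O | intermediate
20 | 13-O-triethylsilyl ether of the target | C=C[C@](C)(O[Si](CC)(CC)CC)CC[C@H]1C(C)=CC[C@H]2C(C)(C)[C@H](O)[C@H](OC(=O)/C(C)=C\C)C[C@]12COC(C)=O | intermediate
21 | (13R)-20-acetoxy-2α-angeloyloxylabda-7,14-diene-3α,13-diol | C=C[C@](C)(O)CC[C@H]1C(C)=CC[C@H]2C(C)(C)[C@H](O)[C@H](OC(=O)/C(C)=C\C)C[C@]12COC(C)=O | target

## Step count and risks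

Total step count: 9. Compound 14 is used as bought.
Longest linear sequence: 9 steps, from 1 to 21.

**Step 8 (the proposed new step).**
- Nitrone formation at the neopentyl ketone may be slow.
- The acylated nitrone may lose a proton from N–CH3 instead of C2.
- Imine 18 may shift its acyl group to nitrogen before hydrolysis.

The fallback uses known chemistry, sets out from 13 and comes back at 19. Soft enolisation of 13 (TMSOTf, Et3N, CH2Cl2, 0 °C; only C2 can enolise) gives the 3-trimethylsilyloxy-2-ene silyl enol ether F1. Rubottom oxidation (m-CPBA 1.0 equiv, NaHCO3, CH2Cl2/hexane, −20 °C, then citric acid/MeOH) attacks this most electron-rich alkene from the open α face and gives the 2α-hydroxy-3-ketone F2. Yamaguchi esterification of F2 with 16, made from 14 (2,4,6-trichlorobenzoyl chloride, Et3N, toluene, 80 °C, conditions known to keep angelates Z), gives 19.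

**Step 6.**
- The tertiary alkoxyl radical may undergo β-scission.
- It may abstract a C12–H and form an 8β,12-ether.
- Acetyl hypoiodite may add to the vinyl group. That adduct would be returned to the alkene by the zinc of step 7.

The fallback changes the radical precursor and avoids both electrophilic iodine and light. It sets out from 7 and comes back at 11. Bromohydroperoxidation of 7 (1,3-dibromo-5,5-dimethylhydantoin, anhydrous H2O2 in Et2O, −40 °C; same α-bromonium and diaxial opening) gives the 7α-bromo-8β-hydroperoxide F3. Its O–O bond is cleaved by divalent iron (FeSO4·7H2O, Cu(OAc)2, AcOH/MeCN, 23 °C, Čeković-type conditions). After 1,5-HAT, the neopentyl C20 radical has no β-hydrogen to lose. It is oxidised by divalent copper and closed by the neighbouring 8β-OH to give 11.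

**Step 3.**
- TESOTf may not discriminate well enough between the two tertiary alcohols.
- An unprotected 13-OH would be destroyed by SOCl2.

The fallback replaces kinetic silylation by the classical ester differentiation and pyrolysis logic. It sets out from 3 and comes back at 6. Exhaustive acetylation (AcCl, N,N-dimethylaniline, CH2Cl2, 23 °C) gives the 8,13-diacetate F4. Partial methanolysis (K2CO3, MeOH, 0 °C) removes the more accessible 13-acetate and gives the 8-monoacetate F5. Thermal syn-elimination of the 8α-acetate (NaHCO3, DMSO, 150 °C) gives 3-oxomanool F6. Silylation of its only hydroxyl (TESOTf, 2,6-lutidine, CH2Cl2, −78 °C) gives 6.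

## Further compounds

F1 | step 8 | (13R)-20-acetoxy-13-(triethylsilyloxy)-3-(trimethylsilyloxy)labda-2,7,14-triene | C=C[C@](C)(O[Si](CC)(CC)CC)CC[C@H]1C(C)=CC[C@H]2C(C)(C)C(O[Si](C)(C)C)=CC[C@]12COC(C)=O
F2 | step 8 | (13R)-20-acetoxy-2α-hydroxy-13-(triethylsilyloxy)labda-7,14-dien-3-one | C=C[C@](C)(O[Si](CC)(CC)CC)CC[C@H]1C(C)=CC[C@H]2C(C)(C)C(=O)[C@H](O)C[C@]12COC(C)=O
F3 | step 6 | (13R)-7α-bromo-8β-hydroperoxy-13-(triethylsilyloxy)labd-14-en-3-one | C=C[C@](C)(O[Si](CC)(CC)CC)CC[C@H]1[C@@](C)(OO)[C@H](Br)C[C@H]2C(C)(C)C(=O)CC[C@]12C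
F4 | step 3 | (13R)-8α,13-diacetoxylabd-14-en-3-one | C=C[C@](C)(OC(C)=O)CC[C@H]1[C@](C)(OC(C)=O)CC[C@H]2C(C)(C)C(=O)CC[C@]12C
F5 | step 3 | (13R)-8α-acetoxy-13-hydroxylabd-14-en-3-one | C=C[C@](C)(O)CC[C@H]1[C@](C)(OC(C)=O)CC[C@H]2C(C)(C)C(=O)CC[C@]12C
F6 | step 3 | 3-oxomanool, (13R)-13-hydroxylabda-8(17),14-dien-3-one | C=C[C@](C)(O)CC[C@H]1C(=C)CC[C@H]2C(C)(C)C(=O)CC[C@]12C
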